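## Retrosynthetic overview

Numbering (cembrane): ring C1–C14, lactone C14–O–C16(=O)–C15(=C17H2)–C1, OH on C3, OAc and Me on C4, OAc on C13, Z-alkenes at C7 and C11. The target comes from its C3 ketone (reduced last), the lactone from a C15 acrylic acid and C14–OH, and that acid from a macrocycle with a vinyl group (C15=C16) on C1.
Key disconnection C2–C3: C3(OH)–C2H2–C1(H)–C15=C16 is a bishomoallylic alcohol, the retron of a nickel-catalysed reductive diene–aldehyde coupling (homoallylation). Run within one chain, a C3 aldehyde and the 2-substituted diene C2=C1–C15=C16 close the 14-membered ring, set C1 and leave the vinyl group.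
The dienyl aldehyde comes from a Z-selective Wittig reaction at C11=C12 between a C3–C11 phosphonium salt and a C12–C16 methyl ketone. Neryl acetate gives C6–C11 and the 7Z-alkene; methallyl alcohol and a Sharpless epoxidation give C3–C5, C18 and the C4 stereocentre.
The ketone comes from 2,3-O-isopropylidene-D-erythronolactone, whose C1–C4 become C12, C13, C14 and C1 with both oxygenated stereocentres; the diene comes from ethylene–alkyne metathesis.
Ring order: dioxolane (from the chiral pool, temporary), then the 14-membered carbocycle (step 17), then the α-methylene-γ-lactone (step 22).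

Key step: step 17

Assumption (chemistry): the C3 carbinol configuration formed in step 17 is not relied on. Both C3 epimers are carried on (C3 is left undefined in the SMILES of 23 and 24), they merge at the ketone in step 19, and C3 is set in step 24.

## Route

Step 1
Reactants: 1 neryl acetate, (2Z)-3,7-dimethylocta-2,6-dien-1-yl acetate
Product: 3 (2Z)-6-hydroxy-3-methylhex-2-en-1-yl acetate, via aldehyde 2 (not isolated)
Conditions: O3 (1 equiv), CH2Cl2–MeOH, pyridine, −78 °C; then NaBH4, −78 → 0 °C
Reagents that add atoms: ozone, [O-][O+]=O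
Why: Ozonolysis with reductive work-up should cleave only the electron-rich terminal alkene, because the 2,3-alkene is deactivated by the allylic acetate, and it leaves the Z-alkene untouched.

Step 2
Reactants: 3 (2Z)-6-hydroxy-3-methylhex-2-en-1-yl acetate
Product: 4 (2Z)-6-chloro-3-methylhex-2-en-1-yl acetate
Conditions: PPh3, N-chlorosuccinimide, CH2Cl2, 0 °C
Reagents that add atoms: N-chlorosuccinimide, O=C1CCC(=O)N1Cl
Why: Appel-type chlorination converts the primary alcohol to the chloride under neutral conditions that spare the allylic acetate.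

Step 3
Reactants: 4 (2Z)-6-chloro-3-methylhex-2-en-1-yl acetate
Product: 5 (2Z)-6-chloro-3-methylhex-2-en-1-ol
Conditions: K2CO3 (cat.), MeOH, 0 °C
Reagents that add atoms: none
Why: Base-catalysed transesterification (methanolysis) frees the allylic alcohol, and the primary alkyl chloride is inert under these cold, weakly basic conditions.

Step 4
Reactants: 5 (2Z)-6-chloro-3-methylhex-2-en-1-ol
Product: 6 (2Z)-1-bromo-6-chloro-3-methylhex-2-ene
Conditions: CBr4, PPh3, CH2Cl2, −20 → 0 °C
Reagents that add atoms: tetrabromomethane, BrC(Br)(Br)Br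
Why: Appel bromination of a primary allylic alcohol is a direct SN2 displacement, so neither allylic transposition nor loss of the Z geometry is expected.

Step 5
Reactants: 6 (2Z)-1-bromo-6-chloro-3-methylhex-2-ene; 7 2-methylprop-2-en-1-ol (methallyl alcohol)
Product: 9 (5Z)-9-chloro-6-methyl-2-methylidenenon-5-en-1-ol, via dianion 8 (not isolated)
Conditions: 7, n-BuLi (2.2 equiv), TMEDA, Et2O–hexane, 0 °C → rt; then 6, THF, −78 → −20 °C; H2O work-up
Reagents that add atoms: none
Why: C-alkylation of the methallyl alcohol dianion (allyl anion alkylation) should occur at the allylic bromide far faster than at the alkyl chloride and gives the 2-substituted allylic alcohol.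

Step 6
Reactants: 9 (5Z)-9-chloro-6-methyl-2-methylidenenon-5-en-1-ol
Product: 10 [(2S)-2-[(3Z)-7-chloro-4-methylhept-3-en-1-yl]oxiran-2-yl]methanol
Conditions: Ti(OiPr)4 (cat.), L-(+)-diethyl tartrate, t-BuOOH, 4 Å molecular sieves, CH2Cl2, −20 °C
Reagents that add atoms: tert-butyl hydroperoxide, CC(C)(C)OO
Why: Sharpless asymmetric epoxidation of the 2-substituted allylic alcohol with the L-(+)-tartrate should give the (S)-epoxide, which fixes the C4 quaternary centre by reagent control; the isolated trisubstituted alkene is not epoxidised.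

Step 7
Reactants: 10 [(2S)-2-[(3Z)-7-chloro-4-methylhept-3-en-1-yl]oxiran-2-yl]methanol
Product: 11 (2S,5Z)-9-chloro-2,6-dimethylnon-5-ene-1,2-diol
Conditions: LiAlH4, THF, 0 °C
Reagents that add atoms: none
Why: Hydride SN2 opening of the 2,2-disubstituted epoxide can only occur at its CH2 terminus, which becomes the C4 methyl group while the tertiary C–O stereocentre is untouched.

Step 8
Reactants: 11 (2S,5Z)-9-chloro-2,6-dimethylnon-5-ene-1,2-diol
Product: 12 (2S,5Z)-9-chloro-2,6-dimethyl-1,2-bis(triethylsilyloxy)non-5-ene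
Conditions: Et3SiOTf (2.4 equiv), 2,6-lutidine, CH2Cl2, −78 → 0 °C
Reagents that add atoms: triethylsilyl trifluoromethanesulfonate, CC[Si](CC)(CC)OS(=O)(=O)C(F)(F)F
Why: Silyl ether formation with the silyl triflate protects both the primary and the hindered tertiary hydroxyl.

Step 9
Reactants: 12 (2S,5Z)-9-chloro-2,6-dimethyl-1,2-bis(triethylsilyloxy)non-5-ene
Product: 13 [(4Z,8S)-4,8-dimethyl-8,9-bis(triethylsilyloxy)non-4-en-1-yl]triphenylphosphonium iodide
Conditions: NaI, PPh3, NaHCO3, MeCN, 80 °C
Reagents that add atoms: triphenylphosphine, c1ccc(cc1)P(c1ccccc1)c1ccccc1; sodium iodide, [Na+].[I-]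
Why: Finkelstein exchange followed by SN2 quaternisation of the phosphine gives the primary phosphonium salt, with bicarbonate buffering to protect the silyl ethers.

Step 10
Reactants: 14 2,3-O-isopropylidene-D-erythronolactone, (3aR,6aR)-2,2-dimethyldihydrofuro[3,4-d][1,3]dioxol-4(3aH)-one
Product: 15 (4R,5R)-5-(hydroxymethyl)-N-methoxy-N,2,2-trimethyl-1,3-dioxolane-4-carboxamide
Conditions: MeNH(OMe)·HCl, AlMe3, CH2Cl2, 0 °C → rt
Reagents that add atoms: N,O-dimethylhydroxylamine hydrochloride, CNOC.Cl
Why: Weinreb aminolysis of the lactone with the aluminium amide opens the ring without touching the two stereocentres.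

Step 11
Reactants: 15 (4R,5R)-5-(hydroxymethyl)-N-methoxy-N,2,2-trimethyl-1,3-dioxolane-4-carboxamide
Product: 16 (4R,5S)-5-formyl-N-methoxy-N,2,2-trimethyl-1,3-dioxolane-4-carboxamide
Conditions: Dess–Martin periodinane, NaHCO3, CH2Cl2, 0 °C → rt
Reagents that add atoms: none
Why: Dess–Martin oxidation gives the α-alkoxy aldehyde under buffered conditions that should not epimerise it.

Step 12
Reactants: 16 (4R,5S)-5-formyl-N-methoxy-N,2,2-trimethyl-1,3-dioxolane-4-carboxamide
Product: 17 (4R,5R)-5-ethynyl-N-methoxy-N,2,2-trimethyl-1,3-dioxolane-4-carboxamide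
Conditions: dimethyl (1-diazo-2-oxopropyl)phosphonate, K2CO3, MeOH, 0 °C → rt
Reagents that add atoms: dimethyl (1-diazo-2-oxopropyl)phosphonate, COP(=O)(OC)C(=[N+]=[N-])C(C)=O
Why: Ohira–Bestmann (Seyferth–Gilbert) homologation converts the aldehyde to the terminal alkyne under mild carbonate conditions that are established for cis-dioxolane α-alkoxy aldehydes.

Step 13
Reactants: 17 (4R,5R)-5-ethynyl-N-methoxy-N,2,2-trimethyl-1,3-dioxolane-4-carboxamide
Product: 18 1-[(4R,5R)-5-ethynyl-2,2-dimethyl-1,3-dioxolan-4-yl]ethan-1-one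
Conditions: MeMgBr (2.5 equiv), THF, −20 → 0 °C
Reagents that add atoms: methylmagnesium bromide, C[Mg]Br
Why: Weinreb ketone synthesis: the chelated tetrahedral intermediate stops the Grignard addition at the methyl ketone.

Step 14
Reactants: 18 1-[(4R,5R)-5-ethynyl-2,2-dimethyl-1,3-dioxolan-4-yl]ethan-1-one
Product: 19 1-[(4R,5R)-5-(buta-1,3-dien-2-yl)-2,2-dimethyl-1,3-dioxolan-4-yl]ethan-1-one
Conditions: ethene (1 atm), second-generation Grubbs catalyst RuCl2(=CHPh)(PCy3)(H2IMes) (5 mol %), CH2Cl2, rt
Reagents that add atoms: ethene, C=C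
Why: Ethylene–alkyne cross enyne metathesis turns the terminal alkyne into the 2-substituted 1,3-diene and tolerates propargylic oxygen substituents.

Step 15
Reactants: 13 [(4Z,8S)-4,8-dimethyl-8,9-bis(triethylsilyloxy)non-4-en-1-yl]triphenylphosphonium iodide; 19 1-[(4R,5R)-5-(buta-1,3-dien-2-yl)-2,2-dimethyl-1,3-dioxolan-4-yl]ethan-1-one
Product: 21 (4S,5R)-5-(buta-1,3-dien-2-yl)-4-[(2Z,6Z,10S)-6,10-dimethyl-10,11-bis(triethylsilyloxy)undeca-2,6-dien-2-yl]-2,2-dimethyl-1,3-dioxolane, via ylide 20 (not isolated)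
Conditions: 13, KN(SiMe3)2, THF, −78 → 0 °C; then 19, −78 °C → rt
Reagents that add atoms: none
Why: Wittig olefination of an α-alkoxy methyl ketone with a non-stabilised ylide is a combination known to place the ylide chain cis to the oxygenated carbon, which is the 11Z geometry required.

Step 16
Reactants: 21 the Wittig product, bis(triethylsilyl) ether with diene and dioxolane
Product: 22 (2S,5Z,9Z)-10-[(4S,5R)-5-(buta-1,3-dien-2-yl)-2,2-dimethyl-1,3-dioxolan-4-yl]-2,6-dimethyl-2-(triethylsilyloxy)undeca-5,9-dienal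
Conditions: (COCl)2, DMSO, CH2Cl2, −78 °C; Et3N, −78 → −20 °C
Reagents that add atoms: none
Why: Swern oxidation is known to cleave and oxidise a primary triethylsilyl ether directly to the aldehyde while a hindered (here tertiary) silyl ether survives.

Step 17
Reactants: 22 the dienyl aldehyde (C3 aldehyde, diene C2=C1–C15=C16)
Product: 23 (1R,4S,7Z,11Z,13S,14R)-1-ethenyl-4,8,12-trimethyl-13,14-(propane-2,2-diyldioxy)-4-(triethylsilyloxy)cyclotetradeca-7,11-dien-3-ol (cembrane locants; both C3 epimers)
Conditions: Ni(acac)2 (20 mol %), Et3B (4 equiv), THF, rt, syringe-pump addition of 22 to 2 mM final concentration, N2; aq. NH4Cl work-up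
Reagents that add atoms: none
Why: Proposed new method: zerovalent nickel (from Ni(acac)2 and Et3B) binds the s-cis diene, and oxidative cyclisation with the Et3B-activated aldehyde forms the C2–C3 bond at the CH2 terminus next to the substituted diene carbon to give an oxanickelacycle with an η3-allyl over C1–C15–C16; ethyl transfer from boron, β-hydride elimination and reductive elimination then place hydrogen on C1 and leave the C15=C16 vinyl group, the alcohol being released as its borinate. The closest known reactions are the Ni(acac)2/Et3B homoallylation of hindered aliphatic aldehydes with isoprene-type dienes (same regiochemistry: bond at C1 of the diene, hydrogen at C2), its intramolecular form for five- and six-membered rings, and nickel-catalysed reductive alkyne–aldehyde macrocyclisations; only the extension to a 14-membered ring is new. The carbocycle closes in a 14-endo-trig sense on the C2=C1 bond, and the 16-membered alternative through C16 is disfavoured by the intrinsic preference for the terminus next to the substituted carbon. C1 is set by hydride delivery from nickel on the diene face that carries the tether: in the rotamer with the dioxolane C14–H eclipsing C1=C2 (least allylic strain) the ring oxygen lies on one face and C13 with its chain on the other, so metal and aldehyde should approach anti to the allylic C–O bond and hydrogen should enter syn to C13, which gives the trans C1/C14 relationship of the target lactone. The C3 carbinol centre is formed without reliable control (Felkin–Anh addition and the usual 1,3-anti preference both favour the 3R epimer), which does not matter because both epimers give the same ketone in step 19. The step needs chemoselectivity for aldehyde and diene, which the inert trisubstituted alkenes, silyl ether and acetal provide, and ring closure over oligomerisation, which slow addition at high dilution and the turn imposed by the two Z-alkenes and the cis-dioxolane should secure.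

Step 18
Reactants: 23 the macrocyclic vinyl carbinol (both C3 epimers)
Product: 24 (1S,4S,7Z,11Z,13S,14R)-1-(2-hydroxyethyl)-4,8,12-trimethyl-13,14-(propane-2,2-diyldioxy)-4-(triethylsilyloxy)cyclotetradeca-7,11-dien-3-ol (both C3 epimers)
Conditions: 9-BBN (2.5 equiv), THF, 0 °C → rt; then NaOH, H2O2, 0 °C
Reagents that add atoms: hydrogen peroxide, OO
Why: Hydroboration–oxidation with 9-BBN is selective for the monosubstituted vinyl group over the trisubstituted ring alkenes and places the hydroxyl on the terminal carbon (C16).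

Step 19
Reactants: 24 the macrocyclic diol (both C3 epimers)
Product: 25 2-[(1S,4S,7Z,11Z,13S,14R)-4,8,12-trimethyl-3-oxo-13,14-(propane-2,2-diyldioxy)-4-(triethylsilyloxy)cyclotetradeca-7,11-dien-1-yl]acetaldehyde
Conditions: Dess–Martin periodinane (3 equiv), NaHCO3, CH2Cl2, rt
Reagents that add atoms: none
Why: Dess–Martin oxidation converts both C3 epimers into one ketone and the primary alcohol into the aldehyde in the same operation.

Step 20
Reactants: 25 the keto aldehyde
Product: 26 2-[(1R,4S,7Z,11Z,13S,14R)-4,8,12-trimethyl-3-oxo-13,14-(propane-2,2-diyldioxy)-4-(triethylsilyloxy)cyclotetradeca-7,11-dien-1-yl]prop-2-enal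
Conditions: aq. CH2O (37%), pyrrolidine (10 mol %), propionic acid (10 mol %), i-PrOH, 45 °C
Reagents that add atoms: formaldehyde, C=O
Why: Organocatalytic α-methylenation (Mannich condensation and elimination through enamine and iminium intermediates) should be selective for the unhindered aldehyde over the neopentyl-type ketone and installs C17.

Step 21
Reactants: 26 the α-methylene aldehyde
Product: 27 2-[(1R,4S,7Z,11Z,13S,14R)-4,8,12-trimethyl-3-oxo-13,14-(propane-2,2-diyldioxy)-4-(triethylsilyloxy)cyclotetradeca-7,11-dien-1-yl]prop-2-enoic acid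
Conditions: NaClO2, NaH2PO4, 2-methylbut-2-ene, t-BuOH–H2O, 0 °C → rt
Reagents that add atoms: sodium chlorite, [Na+].[O-]Cl=O
Why: Pinnick oxidation converts the enal to the acrylic acid without touching the alkenes, the scavenger removing hypochlorite.

Step 22
Reactants: 27 the acrylic acid
Product: 29 (1R,4S,7Z,11Z,13S,14R)-4,13-dihydroxy-3-oxocembra-7,11,15(17)-trien-16,14-olide, via seco acid 28 (not isolated)
Conditions: CF3CO2H–H2O (9:1), CH2Cl2, 0 °C, short reaction time; then concentration from toluene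
Reagents that add atoms: none
Why: Acid hydrolysis removes the acetonide and the tertiary silyl ether, and acid-catalysed lactonisation (5-exo-trig acyl substitution by C14–OH) should then give the γ-lactone, whose five-membered ring forms faster than the six-membered alternative through C13–OH.

Step 23
Reactants: 29 the keto lactone diol
Product: 30 (1R,4S,7Z,11Z,13S,14R)-4,13-diacetoxy-3-oxocembra-7,11,15(17)-trien-16,14-olide
Conditions: Ac2O, DMAP, Et3N, CH2Cl2, rt → 40 °C
Reagents that add atoms: acetic anhydride, CC(=O)OC(C)=O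
Why: DMAP-catalysed acylation acetylates the secondary allylic and the tertiary α-ketol hydroxyls, and no selectivity problem arises because C3 is still a ketone.

Step 24
Reactants: 30 the diacetoxy ketone
Product: 31 (1R,3S,4S,7Z,11Z,13S,14R)-4,13-diacetoxy-3-hydroxycembra-7,11,15(17)-trien-16,14-olide (target)
Conditions: (R)-2-methyl-CBS-oxazaborolidine (1 equiv), catecholborane, toluene–CH2Cl2, −78 → −40 °C; pH 7 work-up
Reagents that add atoms: none
Why: Corey–Bakshi–Shibata reduction: the (R)-oxazaborolidine distinguishes the C2 methylene from the quaternary C4 and, matched with Felkin–Anh attack anti to the C4 acetoxy group, should give the (3S)-alcohol, while catecholborane at low temperature should leave the α-methylene lactone and the acetates alone.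

## Compound list

1 | neryl acetate, (2Z)-3,7-dimethylocta-2,6-dien-1-yl acetate | CC(=O)OC/C=C(/C)CCC=C(C)C | starting material
2 | (2Z)-3-methyl-6-oxohex-2-en-1-yl acetate | CC(=O)OC/C=C(/C)CCC=O | intermediate
3 | (2Z)-6-hydroxy-3-methylhex-2-en-1-yl acetate | CC(=O)OC/C=C(/C)CCCO | intermediate
4 | (2Z)-6-chloro-3-methylhex-2-en-1-yl acetate | CC(=O)OC/C=C(/C)CCCCl | intermediate
5 | (2Z)-6-chloro-3-methylhex-2-en-1-ol | OC/C=C(/C)CCCCl | intermediate
6 | (2Z)-1-bromo-6-chloro-3-methylhex-2-ene | BrC/C=C(/C)CCCCl | intermediate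
7 | 2-methylprop-2-en-1-ol (methallyl alcohol) | C=C(C)CO | starting material
8 | dianion of 7, lithium 2-(lithiomethyl)prop-2-en-1-olate | [Li]CC(=C)CO[Li] | intermediate
9 | (5Z)-9-chloro-6-methyl-2-methylidenenon-5-en-1-ol | OCC(=C)CC/C=C(/C)CCCCl | intermediate
10 | [(2S)-2-[(3Z)-7-chloro-4-methylhept-3-en-1-yl]oxiran-2-yl]methanol | OC[C@]1(CO1)CC/C=C(/C)CCCCl | intermediate
11 | (2S,5Z)-9-chloro-2,6-dimethylnon-5-ene-1,2-diol | OC[C@@](C)(O)CC/C=C(/C)CCCCl | intermediate
12 | (2S,5Z)-9-chloro-2,6-dimethyl-1,2-bis(triethylsilyloxy)non-5-ene | CC[Si](CC)(CC)OC[C@@](C)(O[Si](CC)(CC)CC)CC/C=C(/C)CCCCl | intermediate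
13 | [(4Z,8S)-4,8-dimethyl-8,9-bis(triethylsilyloxy)non-4-en-1-yl]triphenylphosphonium iodide | CC[Si](CC)(CC)OC[C@@](C)(O[Si](CC)(CC)CC)CC/C=C(/C)CCC[P+](c1ccccc1)(c1ccccc1)c1ccccc1.[I-] | intermediate
14 | 2,3-O-isopropylidene-D-erythronolactone, (3aR,6aR)-2,2-dimethyldihydrofuro[3,4-d][1,3]dioxol-4(3aH)-one | O=C1[C@@H]2OC(C)(C)O[C@@H]2CO1 | starting material
15 | (4R,5R)-5-(hydroxymethyl)-N-methoxy-N,2,2-trimethyl-1,3-dioxolane-4-carboxamide | CON(C)C(=O)[C@@H]1OC(C)(C)O[C@@H]1CO | intermediate
16 | (4R,5S)-5-formyl-N-methoxy-N,2,2-trimethyl-1,3-dioxolane-4-carboxamide | CON(C)C(=O)[C@@H]1OC(C)(C)O[C@@H]1C=O | intermediate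
17 | (4R,5R)-5-ethynyl-N-methoxy-N,2,2-trimethyl-1,3-dioxolane-4-carboxamide | CON(C)C(=O)[C@@H]1OC(C)(C)O[C@@H]1C#C | intermediate
18 | 1-[(4R,5R)-5-ethynyl-2,2-dimethyl-1,3-dioxolan-4-yl]ethan-1-one | CC(=O)[C@@H]1OC(C)(C)O[C@@H]1C#C | intermediate
19 | 1-[(4R,5R)-5-(buta-1,3-dien-2-yl)-2,2-dimethyl-1,3-dioxolan-4-yl]ethan-1-one | CC(=O)[C@@H]1OC(C)(C)O[C@@H]1C(=C)C=C | intermediate
20 | ylide, [(4Z,8S)-4,8-dimethyl-8,9-bis(triethylsilyloxy)non-4-en-1-ylidene]triphenylphosphorane | CC[Si](CC)(CC)OC[C@@](C)(O[Si](CC)(CC)CC)CC/C=C(/C)CCC=P(c1ccccc1)(c1ccccc1)c1ccccc1 | intermediate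
21 | (4S,5R)-5-(buta-1,3-dien-2-yl)-4-[(2Z,6Z,10S)-6,10-dimethyl-10,11-bis(triethylsilyloxy)undeca-2,6-dien-2-yl]-2,2-dimethyl-1,3-dioxolane | CC[Si](CC)(CC)OC[C@@](C)(O[Si](CC)(CC)CC)CC/C=C(/C)CC/C=C(/C)[C@@H]1OC(C)(C)O[C@@H]1C(=C)C=C | intermediate
22 | (2S,5Z,9Z)-10-[(4S,5R)-5-(buta-1,3-dien-2-yl)-2,2-dimethyl-1,3-dioxolan-4-yl]-2,6-dimethyl-2-(triethylsilyloxy)undeca-5,9-dienal | O=C[C@@](C)(O[Si](CC)(CC)CC)CC/C=C(/C)CC/C=C(/C)[C@@H]1OC(C)(C)O[C@@H]1C(=C)C=C | intermediate
23 | (1R,4S,7Z,11Z,13S,14R)-1-ethenyl-4,8,12-trimethyl-13,14-(propane-2,2-diyldioxy)-4-(triethylsilyloxy)cyclotetradeca-7,11-dien-3-ol, both C3 epimers | CC1(C)O[C@@H]2[C@@H](C=C)CC(O)[C@@](C)(O[Si](CC)(CC)CC)CC/C=C(/C)CC/C=C(/C)[C@@H]2O1 | intermediate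
24 | (1S,4S,7Z,11Z,13S,14R)-1-(2-hydroxyethyl)-4,8,12-trimethyl-13,14-(propane-2,2-diyldioxy)-4-(triethylsilyloxy)cyclotetradeca-7,11-dien-3-ol, both C3 epimers | CC1(C)O[C@@H]2[C@@H](CCO)CC(O)[C@@](C)(O[Si](CC)(CC)CC)CC/C=C(/C)CC/C=C(/C)[C@@H]2O1 | intermediate
25 | 2-[(1S,4S,7Z,11Z,13S,14R)-4,8,12-trimethyl-3-oxo-13,14-(propane-2,2-diyldioxy)-4-(triethylsilyloxy)cyclotetradeca-7,11-dien-1-yl]acetaldehyde | CC1(C)O[C@@H]2[C@@H](CC=O)CC(=O)[C@@](C)(O[Si](CC)(CC)CC)CC/C=C(/C)CC/C=C(/C)[C@@H]2O1 | intermediate
26 | 2-[(1R,4S,7Z,11Z,13S,14R)-4,8,12-trimethyl-3-oxo-13,14-(propane-2,2-diyldioxy)-4-(triethylsilyloxy)cyclotetradeca-7,11-dien-1-yl]prop-2-enal | CC1(C)O[C@@H]2[C@@H](C(=C)C=O)CC(=O)[C@@](C)(O[Si](CC)(CC)CC)CC/C=C(/C)CC/C=C(/C)[C@@H]2O1 | intermediate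
27 | 2-[(1R,4S,7Z,11Z,13S,14R)-4,8,12-trimethyl-3-oxo-13,14-(propane-2,2-diyldioxy)-4-(triethylsilyloxy)cyclotetradeca-7,11-dien-1-yl]prop-2-enoic acid | CC1(C)O[C@@H]2[C@@H](C(=C)C(O)=O)CC(=O)[C@@](C)(O[Si](CC)(CC)CC)CC/C=C(/C)CC/C=C(/C)[C@@H]2O1 | intermediate
28 | seco acid, 2-[(1R,4S,7Z,11Z,13S,14R)-4,13,14-trihydroxy-4,8,12-trimethyl-3-oxocyclotetradeca-7,11-dien-1-yl]prop-2-enoic acid | O[C@@H]1[C@@H](C(=C)C(O)=O)CC(=O)[C@@](C)(O)CC/C=C(/C)CC/C=C(/C)[C@@H]1O | intermediate
29 | (1R,4S,7Z,11Z,13S,14R)-4,13-dihydroxy-3-oxocembra-7,11,15(17)-trien-16,14-olide | C=C1C(=O)O[C@@H]2[C@@H]1CC(=O)[C@@](C)(O)CC/C=C(/C)CC/C=C(/C)[C@@H]2O | intermediate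
30 | (1R,4S,7Z,11Z,13S,14R)-4,13-diacetoxy-3-oxocembra-7,11,15(17)-trien-16,14-olide | C=C1C(=O)O[C@@H]2[C@@H]1CC(=O)[C@@](C)(OC(C)=O)CC/C=C(/C)CC/C=C(/C)[C@@H]2OC(C)=O | intermediate
31 | (1R,3S,4S,7Z,11Z,13S,14R)-4,13-diacetoxy-3-hydroxycembra-7,11,15(17)-trien-16,14-olide | C=C1C(=O)O[C@@H]2[C@@H]1C[C@H](O)[C@@](C)(OC(C)=O)CC/C=C(/C)CC/C=C(/C)[C@@H]2OC(C)=O | target

## Step count and risks

Total step count: 24. Longest linear sequence: 19 steps (steps 1–9 and 15–24).

Steps most likely to fail:

Step 17 (Proposed new method). The slow 14-membered ring closure may lose to intermolecular diene–aldehyde coupling at the low concentrations required, and nickel may deliver hydrogen to the other diene face, giving the C1 epimer. The fallback uses known chemistry and swaps the order of the two fragment unions; it sets out from 12 and 19 and comes back at 23. Swern oxidation of 12 should give (2S,5Z)-9-chloro-2,6-dimethyl-2-(triethylsilyloxy)non-5-enal F1. The known intermolecular Ni(acac)2/Et3B homoallylation of F1 with diene 19 at normal concentration (a ketone is inert with Et3B) should give the open-chain adduct with the C2–C3 bond, C1–H and the vinyl group already in place, F2, whose C1 epimers can be separated at this acyclic stage. NaI and PPh3 should convert its chloride to the phosphonium iodide F3. Treatment with KN(SiMe3)2 at high dilution should then close the ring at C11=C12 by an intramolecular Wittig reaction on the α-alkoxy methyl ketone, returning 23.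

Step 24. Hydride may add in conjugate fashion to the α-methylene lactone, or facial selectivity at the hindered ketone may be poor. The fallback masks the Michael acceptor; it sets out from 30 and comes back at 31. Conjugate addition of dimethylamine to 30 should give the amine adduct, in which C17 carries NMe2 (C15 epimers), F4. Reduction of its C3 ketone with the same oxazaborolidine, or with LiBH(s-Bu)3 under Felkin–Anh control, should give the (3S)-alcohol F5. Quaternisation with MeI and elimination with aqueous NaHCO3 should regenerate the α-methylene lactone and give 31.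

Step 15. The basic ylide may enolise the α-alkoxy ketone (epimerising C13 to the trans-dioxolane or lowering conversion), and the Z/E ratio may erode. The fallback is a stepwise Horner–Wittig olefination; it sets out from 12 and comes back at 21. Displacement of chloride in 12 with LiPPh2 and oxidation with H2O2 should give the diphenylphosphine oxide F6. Lithiation (n-BuLi, −78 °C) and addition to ketone 19 should give the β-hydroxy phosphine oxides F7, from which the diastereomers that give the Z-alkene on syn-elimination are separated. NaH in DMF should then eliminate diphenylphosphinate stereospecifically to give 21.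

Further compounds
F1 | step 17 | (2S,5Z)-9-chloro-2,6-dimethyl-2-(triethylsilyloxy)non-5-enal | O=C[C@@](C)(O[Si](CC)(CC)CC)CC/C=C(/C)CCCCl
F2 | step 17 | open-chain homoallylation adduct, 1-[(4R,5R)-5-[(3R,6S,9Z)-13-chloro-5-hydroxy-6,10-dimethyl-6-(triethylsilyloxy)trideca-1,9-dien-3-yl]-2,2-dimethyl-1,3-dioxolan-4-yl]ethan-1-one (carbinol epimers) | CC(=O)[C@@H]1OC(C)(C)O[C@@H]1[C@@H](C=C)CC(O)[C@@](C)(O[Si](CC)(CC)CC)CC/C=C(/C)CCCCl
F3 | step 17 | phosphonium iodide of F2 (PPh3+ in place of Cl) | CC(=O)[C@@H]1OC(C)(C)O[C@@H]1[C@@H](C=C)CC(O)[C@@](C)(O[Si](CC)(CC)CC)CC/C=C(/C)CCC[P+](c1ccccc1)(c1ccccc1)c1ccccc1.[I-]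
F4 | step 24 | dimethylamine adduct of 30, 17-(dimethylamino)-15,17-dihydro derivative (C15 epimers) | CN(C)CC1C(=O)O[C@@H]2[C@@H]1CC(=O)[C@@](C)(OC(C)=O)CC/C=C(/C)CC/C=C(/C)[C@@H]2OC(C)=O
F5 | step 24 | (3S)-alcohol of F4 | CN(C)CC1C(=O)O[C@@H]2[C@@H]1C[C@H](O)[C@@](C)(OC(C)=O)CC/C=C(/C)CC/C=C(/C)[C@@H]2OC(C)=O
F6 | step 15 | [(4Z,8S)-4,8-dimethyl-8,9-bis(triethylsilyloxy)non-4-en-1-yl]diphenylphosphine oxide | CC[Si](CC)(CC)OC[C@@](C)(O[Si](CC)(CC)CC)CC/C=C(/C)CCCP(=O)(c1ccccc1)c1ccccc1
F7 | step 15 | β-hydroxy phosphine oxide from F6 and 19 (P on C11, OH on C12; the diastereomers that eliminate to the Z-alkene) | CC[Si](CC)(CC)OC[C@@](C)(O[Si](CC)(CC)CC)CC/C=C(/C)CCC(P(=O)(c1ccccc1)c1ccccc1)C(C)(O)[C@@H]1OC(C)(C)O[C@@H]1C(=C)C=C
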